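## Analysis of the target

Target 12 is a 2H-chromene. Benzene ring A carries an acetyl group at C6 and a methoxy group at C8. Pyran ring B holds O1, the fully substituted carbon C2 and the C3=C4 double bond, which is conjugated with ring A. C2 bears a methyl group and a CH2O arm esterified with (E)-ferulic acid (4), whose guaiacyl ring (ring C) keeps a free phenol. C2 is the only stereocentre (R). It is a tertiary alkyl aryl ether carbon, so it cannot be made by substitution with inversion, and with no second stereocentre to relay from it must be set by a chiral catalyst. The sensitive groups are the ring C phenol (oxidation, alkylation), the cinnamate (nucleophiles, E/Z photoisomerisation), the aryl methyl ketone and the 2H-chromene itself. The chromene can open to an ortho-quinone allide by 6π electrocyclic ring opening in light or on strong heating, and in the open form C2 is planar, so enantiopurity can be lost. The main difficulty is that the two acyclic substituents at C2, CH3 and CH2O-acyl, differ little in size. The route rests on one feature: O1, C8a, C4a and C4 are the four atoms of an ortho-quinone methide, and C2–C3 with its methyl and CH2O-feruloyl groups is a methallyl ester alkene, so one oxidation level below the target ring B is a hetero-Diels–Alder adduct.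

## Retrosynthetic reasoning

12 to 11. The last bond made or broken should be the least consequential, so the ring C phenol is unmasked at the end from its acetate 11. The phenol must stay covered until then: free, it would be oxidised in the dehydrogenation and would compete as an O- and C-nucleophile for quinone methide 9. The forward step has to cleave an aryl ester beside an alkyl cinnamate, which the difference in leaving-group ability allows.

11 to 10. Removing the C3=C4 unsaturation gives chroman 10. This is the move that exposes ring B as a [4+2] adduct. In the forward sense C4 is the only benzylic CH2 in the molecule and is activated by O1 through ring A, so a quinone hydride acceptor should attack there and nowhere else. C2 is quaternary and is not touched.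

10 to 3 and 8 through 9. Cutting C3–C4 and O1–C2 together divides 10 into two pieces of similar size: quinone methide 9, written as its stable precursor 3, and methallyl ester 8. This is the best place to cut because one step then forms both ring bonds, the ring and the stereocentre, with the ferulate already attached. Cutting the ester C–O bond first would leave a chromene methanol whose stereocentre still needs a separate solution. The forward reaction has to dehydrate 3 to 9 under a chiral Brønsted acid and direct O1 to one face of the alkene of 8.

8 to 5 and 6 through 7, and 5 to 4. The ester C–O bond is cut to acid 5 and allylic alcohol 6, joined through acyl chloride 7. Acid 5 is ferulic acid 4 with its phenol acetylated. The acetate is chosen because it survives acid chloride formation, the Brønsted acid and the oxidant, and comes off under conditions that spare the cinnamate.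

3 to 1 and 2. The aryl–CH2 bond ortho to the phenol is cut to acetovanillone 1 and formaldehyde 2. In 1 one ortho position carries the methoxy group and the para position the acetyl group, so only one site can be hydroxymethylated.

## Alternatives that were turned down

Alternative 1: The C3=C4 bond is disconnected by ring-closing metathesis and C2 is set by desymmetrisation. The precursor is triene A1, 1-{3-ethenyl-5-methoxy-4-[(3-methylpenta-1,4-dien-3-yl)oxy]phenyl}ethanone, whose ether carbon carries two enantiotopic vinyl groups. In the forward step Mo(N-2,6-i-Pr2C6H3)(CHCMe2Ph)[3,3'-di-tert-butyl-5,5',6,6'-tetramethylbiphenyl-2,2'-diolate] (hexavalent molybdenum; ligand antipode chosen for the 2S product) joins the ring A vinyl group to one of them and gives vinyl chromene A2, 1-[(2S)-2-ethenyl-8-methoxy-2-methyl-2H-chromen-6-yl]ethanone. A2 is 2S only because vinyl ranks below C3; its spatial arrangement is that of 12.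
- For: the catalyst chooses between two whole vinyl groups, not between CH3 and CH2O-acyl, and this type of desymmetrisation is established. On stereocontrol it stands on firmer ground than step 4. The C3=C4 bond also appears directly, without an oxidation.
- Against: A1 is an aryl ether of a tertiary bis-allylic alcohol, which no simple etherification delivers and which ionises easily. The oxophilic alkylidene may not tolerate the aryl ketone.
- Against, most seriously: A2 must lose one carbon (vinyl to CH2OH) by oxidative cleavage and reduction. The more electron-rich C3=C4 bond and the ketone stand in the way of both operations.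
- Comparison: esterification with 7 and deacetylation would still follow, so at least four steps come after the key step, against two here. The chosen route carries the complete skeleton and the ester through its key step.

Alternative 2: The O1–C2 bond is disconnected by allylic substitution. The precursor is the racemic cyclic carbonate A3, 4-[(Z)-2-(5-acetyl-2-hydroxy-3-methoxyphenyl)ethenyl]-4-methyl-1,3-dioxolan-2-one. Pd2(dba)3 (zerovalent palladium) with a chiral bisphosphine ionises the tertiary allylic C–O bond with decarboxylation. Both enantiomers converge on interconverting π-allyl complexes of divalent palladium, and the phenoxide attacks the methyl-bearing terminus to give hydroxymethyl chromene A4, 1-[(2R)-2-(hydroxymethyl)-8-methoxy-2-methyl-2H-chromen-6-yl]ethanone.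
- For: one step gives ring B, the C3=C4 bond and the free CH2OH from a racemate, and the chromene is never heated. Acylation of A4 with 7 would join the present route at 11. Enantioconvergent tertiary ether formation at a π-allyl has better precedent than the facial control asked of step 4, so this alternative is stronger on that point.
- Against: closure to a six-membered ring with an endocyclic cis double bond needs the aryl group anti on the allyl, the less stable geometry. The syn complex can only react between molecules.
- Against: A3 needs a Z-styrenyl carbonate on a phenol that must be protected and released, which costs four to five steps before the key step.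
- Comparison: the chosen route reaches its key step in three steps from four commodity chemicals and keeps the ester in place.

Alternative 3: The C4–C4a bond is disconnected by hydroarylation. The precursor is the aryl propargyl ether A5, (2R)-2-(4-acetyl-2-methoxyphenoxy)-2-methylbut-3-yn-1-yl (E)-3-(4-acetoxy-3-methoxyphenyl)prop-2-enoate. Ph3PAuNTf2 (monovalent gold) activates the terminal alkyne and the free carbon ortho to the ether oxygen attacks it 6-endo-dig. The product A6 is [(2R)-6-acetyl-8-methoxy-2-methyl-2H-chromen-2-yl]methyl (E)-3-(4-acetoxy-3-methoxyphenyl)prop-2-enoate, identical with 11.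
- For: this ring closure is dependable, leaves C2 as a spectator, needs no oxidation and runs under mild conditions. Only step 6 would follow. As a ring-forming step it is safer than step 4.
- Against: the stereochemical problem is only moved. A tertiary propargylic alcohol with the same CH3 versus CH2O discrimination must first be made in enantioenriched form.
- Against: that alcohol must then be O-arylated at a hindered tertiary alkoxide without passing through a planar propargylic cation. Ring A is also deactivated towards the attack by its acetyl group.
- Comparison: the sequence would be linear and roughly eight to nine steps. The chosen route is shorter and convergent and makes ring and stereocentre in one step, at the price of a less secure key step.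

Key step: step 4

Assumption: the sense of induction of the imidodiphosphorimidate cannot be predicted with confidence. The catalyst enantiomer that favours the 2R adduct is the one used.

## Route

Step 1
Reactants: 1 1-(4-hydroxy-3-methoxyphenyl)ethanone (acetovanillone); 2 formaldehyde
Product: 3 1-[4-hydroxy-3-(hydroxymethyl)-5-methoxyphenyl]ethanone
Conditions: 37% aq. HCHO (5 equiv), NaOH (1.1 equiv), H2O, rt → 40 °C, 3–5 d; then dil. HCl to pH 5
Reagents that add atoms: none
Why: Lederer–Manasse hydroxymethylation: the phenoxide of 1 attacks formaldehyde through its only free ortho carbon (the other ortho position carries OMe, the para position the acetyl group), so a single regioisomer is possible. The para acetyl group slows the reaction but, as part of a vinylogous carboxylate, is also reluctant to enolise.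

Step 2
Reactants: 4 (E)-3-(4-hydroxy-3-methoxyphenyl)prop-2-enoic acid (ferulic acid)
Product: 5 (E)-3-(4-acetoxy-3-methoxyphenyl)prop-2-enoic acid
Conditions: Ac2O, pyridine, rt; then ice/dil. HCl
Reagents that add atoms: acetic anhydride, CC(=O)OC(C)=O
Why: Standard O-acetylation of a phenol. Any mixed anhydride formed at the carboxylic acid is hydrolysed in the aqueous work-up, leaving the aryl acetate.

Step 3
Reactants: 5 (E)-3-(4-acetoxy-3-methoxyphenyl)prop-2-enoic acid; 6 2-methylprop-2-en-1-ol
Product: 8 2-methylprop-2-en-1-yl (E)-3-(4-acetoxy-3-methoxyphenyl)prop-2-enoate, via 4-O-acetylferuloyl chloride 7 (not isolated)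
Conditions: (COCl)2, cat. DMF, CH2Cl2, 0 °C → rt; evaporate; then 6, Et3N, cat. DMAP, CH2Cl2, 0 °C → rt
Reagents that add atoms: oxalyl chloride, O=C(Cl)C(=O)Cl (supplies the chlorine of intermediate 7 only; none of its atoms remain in 8)
Why: Acid chloride formation by DMF-catalysed activation, then DMAP-catalysed acylation of the primary allylic alcohol. The aryl acetate and the E-alkene are inert to both stages.

Step 4
Reactants: 3 1-[4-hydroxy-3-(hydroxymethyl)-5-methoxyphenyl]ethanone; 8 2-methylprop-2-en-1-yl (E)-3-(4-acetoxy-3-methoxyphenyl)prop-2-enoate
Product: 10 [(2R)-6-acetyl-8-methoxy-2-methyl-3,4-dihydro-2H-chromen-2-yl]methyl (E)-3-(4-acetoxy-3-methoxyphenyl)prop-2-enoate, via ortho-quinone methide 9 (not isolated)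
Conditions: imidodiphosphorimidate (whichever enantiomer leads to (2R)-10; two 3,3'-diaryl-BINOL units of like configuration bridged by nitrogen, each phosphorus bearing P=N–SO2CF3; aryl = 3,5-(CF3)2C6H3 as first choice; 5–10 mol%), 5 Å molecular sieves, CHCl3, 0 °C → rt; 3 added slowly to 8 (3 equiv)
Reagents that add atoms: none
Why: Proposed new method: the imidodiphosphorimidate protonates the benzylic hydroxyl of 3 while its anion holds the phenol OH, and loss of water gives quinone methide 9 as a hydrogen-bonded ion pair inside the chiral pocket. The CH2 terminus of the methallyl alkene of 8 attacks the exocyclic methylene of 9 (future C4), positive charge builds at the tertiary carbon, where the neighbouring ester carbonyl can support it, and the quinone methide oxygen closes onto it, an asynchronous concerted inverse-electron-demand hetero-Diels–Alder reaction that forms C3–C4 and O1–C2. Ring B is thus closed by intermolecular [4+2] cycloaddition, with O1, C8a, C4a and C4 from 9 and C2 and C3 from 8. The closest known reaction types are chiral phosphoric acid and imidodiphosphorimidate catalysed [4+2] additions of ortho-quinone methides, generated in situ from ortho-hydroxybenzyl alcohols, to styrenes, and the racemic thermal or acid-promoted addition of ortho-quinone methides to 1,1-disubstituted alkenes. C2 is controlled by the catalyst alone: O1 must bond to the Re face of the disubstituted alkene carbon (CH2O-acyl > =CH2 > CH3) to give 2R, and the confined anion must tell the methyl flank from the acyloxymethyl flank, for which the long feruloyl arm, able to leave the pocket in one direction only, is the handle. Regioselectivity (oxygen to the tertiary carbon) follows from the polarity of both partners; the cinnamate C=C is conjugated and electron-poor and should not compete; C-alkylation of 3 by 9 is blocked because every position ortho and para to the phenol of 3 is substituted, and the acetate lowers the nucleophilicity of ring C. The sieves take up the water, and slow addition of 3 to excess 8 keeps 9 dilute and limits its dimerisation.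

Step 5
Reactants: 10 [(2R)-6-acetyl-8-methoxy-2-methyl-3,4-dihydro-2H-chromen-2-yl]methyl (E)-3-(4-acetoxy-3-methoxyphenyl)prop-2-enoate
Product: 11 [(2R)-6-acetyl-8-methoxy-2-methyl-2H-chromen-2-yl]methyl (E)-3-(4-acetoxy-3-methoxyphenyl)prop-2-enoate
Conditions: DDQ (1.5–2 equiv), benzene, 80 °C, N2, dark
Reagents that add atoms: none
Why: Quinone dehydrogenation of a chroman: DDQ abstracts hydride from benzylic C4, the cation being stabilised by O1 through ring A, and loss of a C3 proton gives the conjugated C3=C4 bond. C2 is quaternary and is not involved, and the acetate keeps ring C from being oxidised; light is excluded and heating kept short so that the chromene does not ring-open.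

Step 6
Reactants: 11 [(2R)-6-acetyl-8-methoxy-2-methyl-2H-chromen-2-yl]methyl (E)-3-(4-acetoxy-3-methoxyphenyl)prop-2-enoate
Product: 12 [(2R)-6-acetyl-8-methoxy-2-methyl-2H-chromen-2-yl]methyl (E)-3-(4-hydroxy-3-methoxyphenyl)prop-2-enoate (CNP0168033.1)
Conditions: pyrrolidine (3 equiv), CH2Cl2, 0 °C → rt, dark; then dil. aq. citric acid
Reagents that add atoms: none
Why: Aminolysis of an aryl acetate: phenoxide is a far better leaving group than the neopentyl-type alkoxide of the ferulate ester, so the amine should remove only the acetyl group at room temperature. The stereocentre, the E-cinnamate and the ketone are not affected.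

## Compound list

1 | 1-(4-hydroxy-3-methoxyphenyl)ethanone (acetovanillone) | CC(=O)c1ccc(O)c(OC)c1 | starting material
2 | formaldehyde | C=O | starting material
3 | 1-[4-hydroxy-3-(hydroxymethyl)-5-methoxyphenyl]ethanone | CC(=O)c1cc(CO)c(O)c(OC)c1 | intermediate
4 | (E)-3-(4-hydroxy-3-methoxyphenyl)prop-2-enoic acid (ferulic acid) | COc1cc(/C=C/C(=O)O)ccc1O | starting material
5 | (E)-3-(4-acetoxy-3-methoxyphenyl)prop-2-enoic acid | COc1cc(/C=C/C(=O)O)ccc1OC(C)=O | intermediate
6 | 2-methylprop-2-en-1-ol | CC(=C)CO | starting material
7 | (E)-3-(4-acetoxy-3-methoxyphenyl)prop-2-enoyl chloride | COc1cc(/C=C/C(=O)Cl)ccc1OC(C)=O | intermediate (not isolated)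
8 | 2-methylprop-2-en-1-yl (E)-3-(4-acetoxy-3-methoxyphenyl)prop-2-enoate | CC(=C)COC(=O)/C=C/c1ccc(OC(C)=O)c(OC)c1 | intermediate
9 | 4-acetyl-2-methoxy-6-methylidenecyclohexa-2,4-dien-1-one | O=C1C(OC)=CC(C(C)=O)=CC1=C | intermediate (not isolated)
10 | [(2R)-6-acetyl-8-methoxy-2-methyl-3,4-dihydro-2H-chromen-2-yl]methyl (E)-3-(4-acetoxy-3-methoxyphenyl)prop-2-enoate | COc1cc(/C=C/C(=O)OC[C@@]2(C)CCc3cc(C(C)=O)cc(OC)c3O2)ccc1OC(C)=O | intermediate
11 | [(2R)-6-acetyl-8-methoxy-2-methyl-2H-chromen-2-yl]methyl (E)-3-(4-acetoxy-3-methoxyphenyl)prop-2-enoate | COc1cc(/C=C/C(=O)OC[C@@]2(C)C=Cc3cc(C(C)=O)cc(OC)c3O2)ccc1OC(C)=O | intermediate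
12 | [(2R)-6-acetyl-8-methoxy-2-methyl-2H-chromen-2-yl]methyl (E)-3-(4-hydroxy-3-methoxyphenyl)prop-2-enoate | COc1cc(/C=C/C(=O)OC[C@@]2(C)C=Cc3cc(C(C)=O)cc(OC)c3O2)ccc1O | target

## Step count and risks

Total: 6 steps. Longest linear sequence: 5 steps (4 → 5 → 8 → 10 → 11 → 12); the other branch (1 → 3) joins at step 4.

**Step 4 (key step, the only one beyond known chemistry).**
- Poor facial discrimination is the most likely failure, because the catalyst has to tell a methyl group from a CH2O-acyl group on an alkene that offers no binding site near the reacting carbon.
- Slow ionisation of 3 is the second risk: the para acetyl group withdraws the electron density that would otherwise push out the benzylic hydroxyl, so conversion may stall.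
- Self-reaction of 9 (dimerisation, ether formation with 3) is the third, since the alkene of 8 is only moderately nucleophilic.
- Fallback, from 3 and 8, returning at 10: the two are heated without acid in 1,2-dichlorobenzene at about 170 °C (sealed vessel, BHT as inhibitor, excess 8). Thermal dehydration gives 9, which adds to 8 with the same regiochemistry and should give racemic [6-acetyl-8-methoxy-2-methyl-3,4-dihydro-2H-chromen-2-yl]methyl (E)-3-(4-acetoxy-3-methoxyphenyl)prop-2-enoate F1. Preparative chromatography on a polysaccharide chiral stationary phase then resolves F1 into 10 and [(2S)-6-acetyl-8-methoxy-2-methyl-3,4-dihydro-2H-chromen-2-yl]methyl (E)-3-(4-acetoxy-3-methoxyphenyl)prop-2-enoate F2, which is set aside. The fraction carried on must have its absolute configuration assigned before use.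

**Step 5.**
- Hydride abstraction may be sluggish, because the 6-acetyl group competes for the O1 lone pair that stabilises the C4 cation.
- The longer the product chromene is heated, the more reversible electrocyclic ring opening can lower its enantiopurity. Over-oxidation by excess quinone is a further risk.
- Fallback, from 10, returning at 11: radical bromination with N-bromosuccinimide and AIBN in PhCF3 at 80 °C should put bromine at C4, the only benzylic CH2, giving [(2R)-6-acetyl-4-bromo-8-methoxy-2-methyl-3,4-dihydro-2H-chromen-2-yl]methyl (E)-3-(4-acetoxy-3-methoxyphenyl)prop-2-enoate F3 as a mixture of C4 epimers. DBU in THF at rt in the dark then eliminates HBr across C3–C4 (only C3 has β-hydrogens) to give 11, so the chromene itself is never heated.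

**Step 1.**
- The electron-poor phenoxide reacts slowly, and during the long reaction time the product can condense with unreacted 1 to a methylene-bridged dimer.
- Aldol-type hydroxymethylation at the acetyl group is a minor competing path.
- Fallback, from 1 and 2, returning at 3: Blanc chloromethylation (2, concentrated HCl, rt) should give 1-[3-(chloromethyl)-4-hydroxy-5-methoxyphenyl]ethanone F4, the acetyl and hydroxyl groups both directing to the same carbon. The reactive benzylic chloride of F4 is then hydrolysed with aqueous NaHCO3 in acetone at rt to 3.

## Further compounds

F1 | step 4 | racemic [6-acetyl-8-methoxy-2-methyl-3,4-dihydro-2H-chromen-2-yl]methyl (E)-3-(4-acetoxy-3-methoxyphenyl)prop-2-enoate | COc1cc(/C=C/C(=O)OCC2(C)CCc3cc(C(C)=O)cc(OC)c3O2)ccc1OC(C)=O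
F2 | step 4 | [(2S)-6-acetyl-8-methoxy-2-methyl-3,4-dihydro-2H-chromen-2-yl]methyl (E)-3-(4-acetoxy-3-methoxyphenyl)prop-2-enoate | COc1cc(/C=C/C(=O)OC[C@]2(C)CCc3cc(C(C)=O)cc(OC)c3O2)ccc1OC(C)=O
F3 | step 5 | [(2R)-6-acetyl-4-bromo-8-methoxy-2-methyl-3,4-dihydro-2H-chromen-2-yl]methyl (E)-3-(4-acetoxy-3-methoxyphenyl)prop-2-enoate (both C4 epimers) | COc1cc(/C=C/C(=O)OC[C@@]2(C)CC(Br)c3cc(C(C)=O)cc(OC)c3O2)ccc1OC(C)=O
F4 | step 1 | 1-[3-(chloromethyl)-4-hydroxy-5-methoxyphenyl]ethanone | CC(=O)c1cc(CCl)c(O)c(OC)c1
A1 | alternative 1 | 1-{3-ethenyl-5-methoxy-4-[(3-methylpenta-1,4-dien-3-yl)oxy]phenyl}ethanone | C=CC(C)(C=C)Oc1c(C=C)cc(C(C)=O)cc1OC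
A2 | alternative 1 | 1-[(2S)-2-ethenyl-8-methoxy-2-methyl-2H-chromen-6-yl]ethanone | C=C[C@@]1(C)C=Cc2cc(C(C)=O)cc(OC)c2O1
A3 | alternative 2 | racemic 4-[(Z)-2-(5-acetyl-2-hydroxy-3-methoxyphenyl)ethenyl]-4-methyl-1,3-dioxolan-2-one | CC(=O)c1cc(/C=C\C2(C)COC(=O)O2)c(O)c(OC)c1
A4 | alternative 2 | 1-[(2R)-2-(hydroxymethyl)-8-methoxy-2-methyl-2H-chromen-6-yl]ethanone | OC[C@@]1(C)C=Cc2cc(C(C)=O)cc(OC)c2O1
A5 | alternative 3 | (2R)-2-(4-acetyl-2-methoxyphenoxy)-2-methylbut-3-yn-1-yl (E)-3-(4-acetoxy-3-methoxyphenyl)prop-2-enoate | COc1cc(/C=C/C(=O)OC[C@@](C)(C#C)Oc2ccc(C(C)=O)cc2OC)ccc1OC(C)=O
A6 | alternative 3 | [(2R)-6-acetyl-8-methoxy-2-methyl-2H-chromen-2-yl]methyl (E)-3-(4-acetoxy-3-methoxyphenyl)prop-2-enoate (same structure as 11) | COc1cc(/C=C/C(=O)OC[C@@]2(C)C=Cc3cc(C(C)=O)cc(OC)c3O2)ccc1OC(C)=O
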